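**Plan**

- Retrosynthetic cuts, in order: (a) the C–C and C–O bonds that hold the pendant methyl-lactone on the free pyrrole α-carbon; (b) the methyl on the fused lactone; (c) the bond from the pyrrole β-carbon to the lactone β-carbon, which opens the cyclohexane and leaves a butenolide; (d) two azepine bonds at once, pyrrole α-carbon to ring-fusion CH and the middle CH2–CH2 bond of the N-to-CH bridge.
- Feature behind (d): in the azepine, the ring-fusion CH and the CH2 two atoms further on are the β-carbon and carbonyl carbon of an enal (a 1,3-dielectrophile). The pyrrole α-carbon and the second carbon of the N-ethyl arm, once that carbon is a phosphonium ylide, are the ends of a four-atom C,C-dinucleophile. Friedel–Crafts addition followed by Wittig closure is therefore a (4+3) annulation; phosphorus leaves as Ph3PO and the alkene is hydrogenated later.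
- Forward order: purchased pyrrole, then azepine (key step, joins the two halves), then cyclohexane and fused lactone together (tethered Michael addition), then lactone methyl, then pendant lactone.
- Stereochemistry: ethyl- and O-bearing carbons from a catalyst-controlled syn pentenylboration; azepine ring-fusion CH from the imidazolidinone catalyst; lactone ring fusion from the tether (cis only); lactone methyl from convex-face hydrogenation; pendant-lactone methyl from (S)-methylsuccinic acid and its O–CH from asymmetric transfer hydrogenation.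

Key step: step 6

Remark: compounds 1, 3, 6 and 23, 1-allylpyrrole and (S)-2-methylpent-4-enoic acid are taken as purchasable, and the sense of induction of each chiral catalyst is assigned by analogy with its behaviour toward simple aldehydes and ketones.

**Step 1**
Reactants: 1 1-(2-bromoethyl)-1H-pyrrole
Product: 2 [2-(1H-pyrrol-1-yl)ethyl]triphenylphosphonium bromide
Conditions: PPh3 (1.1 equiv), MeCN, 80 °C
Reagents that add atoms: triphenylphosphine, c1ccc(cc1)P(c1ccccc1)c1ccccc1
Why: SN2 displacement of the primary bromide by PPh3 (phosphonium salt formation) should be clean because the pyrrole nitrogen lone pair is part of the aromatic sextet and does not compete.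

**Step 2**
Reactants: 3 (Z)-pent-2-ene
Product: 5 (Z)-4,4,5,5-tetramethyl-2-(pent-2-en-1-yl)-1,3,2-dioxaborolane, via (Z)-pent-2-enylpotassium 4 (not isolated)
Conditions: n-BuLi, KOtBu, THF, −78 → −50 °C; i-PrOBpin, −78 °C; 1 M HCl, 0 °C
Reagents that add atoms: potassium tert-butoxide, CC(C)(C)[O-].[K+] (the potassium of 4); 2-isopropoxy-4,4,5,5-tetramethyl-1,3,2-dioxaborolane, CC(C)OB1OC(C)(C)C(C)(C)O1
Why: Superbase allylic metalation (butylpotassium made in the flask) should deprotonate the methyl group of the cis-alkene to the configurationally stable Z-allylpotassium 4, which the borate traps at its CH2 terminus with the Z geometry intact.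

**Step 3**
Reactants: 5 (Z)-4,4,5,5-tetramethyl-2-(pent-2-en-1-yl)-1,3,2-dioxaborolane; 6 3-(trimethylsilyl)prop-2-ynal
Product: 8 (3S,4R)-4-ethyl-1-(trimethylsilyl)hex-5-en-1-yn-3-ol, via pinacol borate ester of the alcohol 7 (not isolated)
Conditions: (S)-TRIP [(S)-3,3'-bis(2,4,6-triisopropylphenyl)-1,1'-binaphthyl-2,2'-diyl hydrogen phosphate] (5 mol %), 4 Å molecular sieves, toluene, −30 °C; then H2O
Reagents that add atoms: none
Why: Chiral phosphoric acid-catalysed allylboration through a closed chair transition state should give the syn ethyl/hydroxyl pair from the Z-boronate and the (3S) carbinol from the (S)-acid, which sets the ethyl-bearing and the O-bearing stereocenters of the target.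

**Step 4**
Reactants: 8 (3S,4R)-4-ethyl-1-(trimethylsilyl)hex-5-en-1-yn-3-ol
Product: 9 tert-butyl{[(3S,4R)-4-ethyl-1-(trimethylsilyl)hex-5-en-1-yn-3-yl]oxy}dimethylsilane
Conditions: TBSCl, imidazole, DMF, rt
Reagents that add atoms: tert-butyldimethylsilyl chloride, CC(C)(C)[Si](C)(C)Cl
Why: Standard silylation of a secondary alcohol; the ether keeps the hydroxyl out of hemiacetal and alkoxide chemistry in step 6.

**Step 5**
Reactants: 9 tert-butyl{[(3S,4R)-4-ethyl-1-(trimethylsilyl)hex-5-en-1-yn-3-yl]oxy}dimethylsilane
Product: 10 (2E,4R,5S)-5-[(tert-butyldimethylsilyl)oxy]-4-ethyl-7-(trimethylsilyl)hept-2-en-6-ynal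
Conditions: (E)-but-2-enal (5 equiv), second-generation Hoveyda–Grubbs catalyst (5 mol %), CH2Cl2, 40 °C
Reagents that add atoms: (E)-but-2-enal, C/C=C/C=O
Why: Olefin cross-metathesis of the terminal alkene with excess crotonaldehyde should give the E-enal with loss of propene, the silyl-capped alkyne and the silyl ether being inert to the ruthenium carbene.

**Step 6**
Reactants: 10 (2E,4R,5S)-5-[(tert-butyldimethylsilyl)oxy]-4-ethyl-7-(trimethylsilyl)hept-2-en-6-ynal; 2 [2-(1H-pyrrol-1-yl)ethyl]triphenylphosphonium bromide
Product: 13 tert-butyl{[(3S,4R)-4-[(9R)-8,9-dihydro-5H-pyrrolo[1,2-a]azepin-9-yl]-1-(trimethylsilyl)hex-1-yn-3-yl]oxy}dimethylsilane, via aldehyde phosphonium bromide 11 (not isolated), via phosphonium ylide 12 (not isolated)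
Conditions: (5R)-5-benzyl-2,2,3-trimethylimidazolidin-4-one·CF3CO2H (20 mol %), CH2Cl2/i-PrOH (9:1), −40 → −20 °C, slow addition of 10 to 2 (1.2 equiv); then evaporation, THF (0.005 M), KN(SiMe3)2 (1.6 equiv), −78 °C → rt
Reagents that add atoms: none
Why: The secondary amine condenses with 10 to the E-iminium ion, the α-carbon of pyrrole 2 adds to its β-carbon and hydrolysis of the enamine releases aldehyde 11 (first bond); base then makes ylide 12, whose carbon attacks the tethered aldehyde, and the oxaphosphetane collapses to the Z-alkene with loss of Ph3PO (second bond). The closest known reaction types are the iminium-catalysed Friedel–Crafts alkylation of N-alkylpyrroles with enals and the intramolecular Wittig olefination; run in one flask they amount to a (4+3) annulation of a four-atom C,C-dinucleophile with a 1,3-dielectrophile. Only the azepine is closed, by carbonyl olefination (ylide carbon onto the aldehyde, seven-membered, the pyrrole N–C bond being part of the new ring). The new stereocenter at the ring-fusion CH is set by the catalyst, whose benzyl group covers one face of the iminium ion, the (5R) enantiomer being the one expected to give the (R) centre and to override the weak bias of the neighbouring ethyl-bearing centre. The step needs 1,4- instead of 1,2-addition and pyrrole α- instead of β-attack (iminium activation and the intrinsic α-preference of N-alkylpyrroles), mono- instead of 2,5-dialkylation (slow addition of 10 to a small excess of 2) and ring closure instead of intermolecular olefination (one ylide and one aldehyde in the same molecule at high dilution).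

**Step 7**
Reactants: 13 tert-butyl{[(3S,4R)-4-[(9R)-8,9-dihydro-5H-pyrrolo[1,2-a]azepin-9-yl]-1-(trimethylsilyl)hex-1-yn-3-yl]oxy}dimethylsilane
Product: 15 methyl (4S,5R)-4-[(tert-butyldimethylsilyl)oxy]-5-[(9R)-8,9-dihydro-5H-pyrrolo[1,2-a]azepin-9-yl]hept-2-ynoate, via lithium acetylide 14 (not isolated)
Conditions: MeLi·LiBr (1.5 equiv), THF, 0 °C → rt; then ClCO2Me, −78 °C
Reagents that add atoms: methyllithium, [Li]C (the lithium of 14); methyl chloroformate, COC(=O)Cl
Why: MeLi·LiBr should cleave the alkynyl C–Si bond to the lithium acetylide 14 while leaving the silyl ether alone, and the acetylide is then acylated at carbon by the chloroformate (acetylide carboxylation).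

**Step 8**
Reactants: 15 methyl (4S,5R)-4-[(tert-butyldimethylsilyl)oxy]-5-[(9R)-8,9-dihydro-5H-pyrrolo[1,2-a]azepin-9-yl]hept-2-ynoate
Product: 18 (5R)-5-{(1R)-1-[(9R)-8,9-dihydro-5H-pyrrolo[1,2-a]azepin-9-yl]propyl}furan-2(5H)-one, via (Z)-enoate silyl ether 16 (not isolated), via (Z)-hydroxy enoate 17 (not isolated)
Conditions: H2 (1 atm), Pd/CaCO3 poisoned with Pb(OAc)2 (Lindlar catalyst), quinoline, EtOAc, rt; filtration; then HF·pyridine, THF, 0 °C → rt
Reagents that add atoms: none
Why: Lindlar semi-hydrogenation should stop at the Z-enoate without touching the ring alkene or the pyrrole, and fluoride desilylation frees the γ-hydroxyl, which lactonizes onto the cis-disposed ester to the butenolide with retention at the O-bearing carbon.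

**Step 9**
Reactants: 18 (5R)-5-{(1R)-1-[(9R)-8,9-dihydro-5H-pyrrolo[1,2-a]azepin-9-yl]propyl}furan-2(5H)-one
Product: 19 tetracyclic lactone (pyrrole fused at its α,β-bond to the new cyclohexane; cis-fused γ-butyrolactone with α-CH2; Z-alkene in the azepine; azepine CH R, ethyl CH R, O–CH S, lactone β-CH R)
Conditions: Sc(OTf)3 (20 mol %), 1,2-dichloroethane (0.01 M), 60 °C
Reagents that add atoms: none
Why: In this Lewis acid-promoted intramolecular Friedel–Crafts Michael addition (6-exo) only the pyrrole β-carbon next to the substituted α-carbon can reach the butenolide β-carbon, and because the tether starts at the lactone γ-carbon it must add to the face syn to itself, so the cyclohexane closes with a cis ring fusion and the new lactone β-stereocenter is set by the O-bearing centre.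

**Step 10**
Reactants: 19 tetracyclic lactone
Product: 21 α-methylene tetracyclic lactone (19 with C=CH2 at the lactone α-carbon; lactone β-CH now S by priority change only), via sodium enolate of the α-formyl lactone 20 (not isolated)
Conditions: NaH, HCO2Et, THF, 0 °C → rt; then (CH2O)n, THF, 65 °C
Reagents that add atoms: sodium hydride, [Na+].[H-] (the sodium of 20); ethyl formate, CCOC=O (the formyl group of 20); formaldehyde as paraformaldehyde, C=O (the methylene of 21)
Why: Claisen formylation followed by formaldehyde-induced deformylative methylenation gives the α-methylene lactone under basic conditions that leave the free pyrrole α-carbon alone, which an iminium-based methylenation would attack.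

**Step 11**
Reactants: 21 α-methylene tetracyclic lactone
Product: 22 saturated tetracyclic methyl lactone (azepine CH R, ethyl CH R, O–CH S, lactone β-CH R, lactone α-CH(CH3) R; pyrrole α-carbon free)
Conditions: H2 (1 atm), RhCl(PPh3)3 (10 mol %), benzene/EtOH (1:1), rt
Reagents that add atoms: none
Why: Homogeneous hydrogenation should deliver hydrogen to the exocyclic methylene from the convex face of the cis-fused lactone, which puts the methyl on the concave face cis to the pyrrole-bound carbon as in the target, and it also saturates the azepine alkene while the pyrrole stays intact.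

**Step 12**
Reactants: 23 (S)-2-methylsuccinic acid
Product: 24 (S)-methylsuccinic anhydride [(3S)-3-methyloxolane-2,5-dione]
Conditions: AcCl, 55 °C; evaporation
Reagents that add atoms: none
Why: Cyclodehydration of a 1,4-diacid with acetyl chloride (anhydride formation) does not involve the stereocenter.

**Step 13**
Reactants: 22 saturated tetracyclic methyl lactone; 24 (S)-methylsuccinic anhydride
Product: 25 γ-keto acid (22 carrying a (3S)-3-carboxybutanoyl group, C(=O)CH2CH(CH3)CO2H, on the free pyrrole α-carbon)
Conditions: AlCl3 (2.5 equiv), CH2Cl2, −20 → 0 °C; dilute HCl work-up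
Reagents that add atoms: none
Why: Friedel–Crafts acylation at the only unsubstituted pyrrole α-carbon, the site of highest intrinsic nucleophilicity (a late C–H functionalization), with the anhydride opening at its less hindered carbonyl remote from the methyl; the stereocenter is not α to the acylium carbon and should survive.

**Step 14**
Reactants: 25 γ-keto acid
Product: 27 target CNP0232452.4, via (R)-hydroxy acid 26 (not isolated)
Conditions: RuCl(p-cymene)[(R,R)-TsDPEN] (2 mol %), HCO2Na, H2O/MeOH (1:1), 40 °C; then pH 6, extraction, EDC·HCl, DMAP (cat.), CH2Cl2, 0 °C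
Reagents that add atoms: none
Why: Asymmetric transfer hydrogenation of the heteroaryl ketone in neutral formate, with the (R,R)-ligand expected to give the (R)-carbinol as for aryl alkyl ketones, followed by carbodiimide lactonization in which the alcohol attacks the activated acid so that the carbinol configuration is retained; together with the methyl centre from 23 this defines the trans lactone.

**Compound list**

1 | 1-(2-bromoethyl)-1H-pyrrole | BrCCn1cccc1 | starting material
2 | [2-(1H-pyrrol-1-yl)ethyl]triphenylphosphonium bromide | [Br-].c1ccn(CC[P+](c2ccccc2)(c2ccccc2)c2ccccc2)c1 | intermediate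
3 | (Z)-pent-2-ene | C/C=C\CC | starting material
4 | (Z)-pent-2-enylpotassium | [K]C/C=C\CC | intermediate
5 | (Z)-4,4,5,5-tetramethyl-2-(pent-2-en-1-yl)-1,3,2-dioxaborolane | CC/C=C\CB1OC(C)(C)C(C)(C)O1 | intermediate
6 | 3-(trimethylsilyl)prop-2-ynal | C[Si](C)(C)C#CC=O | starting material
7 | 2-{[(3S,4R)-4-ethyl-1-(trimethylsilyl)hex-5-en-1-yn-3-yl]oxy}-4,4,5,5-tetramethyl-1,3,2-dioxaborolane | CC[C@H](C=C)[C@@H](C#C[Si](C)(C)C)OB1OC(C)(C)C(C)(C)O1 | intermediate
8 | (3S,4R)-4-ethyl-1-(trimethylsilyl)hex-5-en-1-yn-3-ol | CC[C@H](C=C)[C@@H](C#C[Si](C)(C)C)O | intermediate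
9 | tert-butyl{[(3S,4R)-4-ethyl-1-(trimethylsilyl)hex-5-en-1-yn-3-yl]oxy}dimethylsilane | CC[C@H](C=C)[C@@H](C#C[Si](C)(C)C)O[Si](C)(C)C(C)(C)C | intermediate
10 | (2E,4R,5S)-5-[(tert-butyldimethylsilyl)oxy]-4-ethyl-7-(trimethylsilyl)hept-2-en-6-ynal | CC[C@H](/C=C/C=O)[C@@H](C#C[Si](C)(C)C)O[Si](C)(C)C(C)(C)C | intermediate
11 | [2-(2-{(3R,4R,5S)-5-[(tert-butyldimethylsilyl)oxy]-4-ethyl-1-oxo-7-(trimethylsilyl)hept-6-yn-3-yl}-1H-pyrrol-1-yl)ethyl]triphenylphosphonium bromide | CC[C@H]([C@@H](CC=O)c1cccn1CC[P+](c1ccccc1)(c1ccccc1)c1ccccc1)[C@@H](C#C[Si](C)(C)C)O[Si](C)(C)C(C)(C)C.[Br-] | intermediate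
12 | [2-(2-{(3R,4R,5S)-5-[(tert-butyldimethylsilyl)oxy]-4-ethyl-1-oxo-7-(trimethylsilyl)hept-6-yn-3-yl}-1H-pyrrol-1-yl)ethylidene]triphenylphosphorane | CC[C@H]([C@@H](CC=O)c1cccn1CC=P(c1ccccc1)(c1ccccc1)c1ccccc1)[C@@H](C#C[Si](C)(C)C)O[Si](C)(C)C(C)(C)C | intermediate
13 | tert-butyl{[(3S,4R)-4-[(9R)-8,9-dihydro-5H-pyrrolo[1,2-a]azepin-9-yl]-1-(trimethylsilyl)hex-1-yn-3-yl]oxy}dimethylsilane | CC[C@H]([C@H]1CC=CCn2cccc12)[C@@H](C#C[Si](C)(C)C)O[Si](C)(C)C(C)(C)C | intermediate
14 | {(3S,4R)-3-[(tert-butyldimethylsilyl)oxy]-4-[(9R)-8,9-dihydro-5H-pyrrolo[1,2-a]azepin-9-yl]hex-1-yn-1-yl}lithium | CC[C@H]([C@H]1CC=CCn2cccc12)[C@@H](C#C[Li])O[Si](C)(C)C(C)(C)C | intermediate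
15 | methyl (4S,5R)-4-[(tert-butyldimethylsilyl)oxy]-5-[(9R)-8,9-dihydro-5H-pyrrolo[1,2-a]azepin-9-yl]hept-2-ynoate | CC[C@H]([C@H]1CC=CCn2cccc12)[C@@H](C#CC(=O)OC)O[Si](C)(C)C(C)(C)C | intermediate
16 | methyl (2Z,4R,5R)-4-[(tert-butyldimethylsilyl)oxy]-5-[(9R)-8,9-dihydro-5H-pyrrolo[1,2-a]azepin-9-yl]hept-2-enoate | CC[C@H]([C@H]1CC=CCn2cccc12)[C@@H](/C=C\C(=O)OC)O[Si](C)(C)C(C)(C)C | intermediate
17 | methyl (2Z,4R,5R)-5-[(9R)-8,9-dihydro-5H-pyrrolo[1,2-a]azepin-9-yl]-4-hydroxyhept-2-enoate | CC[C@H]([C@H]1CC=CCn2cccc12)[C@@H](/C=C\C(=O)OC)O | intermediate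
18 | (5R)-5-{(1R)-1-[(9R)-8,9-dihydro-5H-pyrrolo[1,2-a]azepin-9-yl]propyl}furan-2(5H)-one | CC[C@H]([C@H]1CC=CCn2cccc12)[C@@H]1OC(=O)C=C1 | intermediate
19 | tetracyclic lactone: pyrrole fused to a cyclohexane bearing a cis-fused γ-butyrolactone (α-CH2) and bridged from N by CH2–CH=CH–CH2 (Z); azepine CH R, ethyl CH R, O–CH S, lactone β-CH R | CC[C@H]1[C@@H]2OC(=O)C[C@@H]2c2ccn3c2[C@@H]1CC=CC3 | intermediate
20 | sodium enolate of the α-formyl derivative of 19 | CC[C@H]1[C@@H]2OC(=O)C(=C[O-])[C@@H]2c2ccn3c2[C@@H]1CC=CC3.[Na+] | intermediate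
21 | α-methylene lactone: 19 with C=CH2 at the lactone α-carbon (lactone β-CH S by priority change, same geometry) | CC[C@H]1[C@@H]2OC(=O)C(=C)[C@@H]2c2ccn3c2[C@@H]1CC=CC3 | intermediate
22 | saturated tetracyclic methyl lactone: azepine CH R, ethyl CH R, O–CH S, lactone β-CH R, lactone α-CH(CH3) R; pyrrole α-carbon free | CC[C@H]1[C@@H]2OC(=O)[C@H](C)[C@@H]2c2ccn3c2[C@@H]1CCCC3 | intermediate
23 | (S)-2-methylsuccinic acid | C[C@@H](CC(=O)O)C(=O)O | starting material
24 | (S)-methylsuccinic anhydride, (3S)-3-methyloxolane-2,5-dione | C[C@H]1CC(=O)OC1=O | intermediate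
25 | γ-keto acid: 22 with a (3S)-3-carboxybutanoyl group on the pyrrole α-carbon | CC[C@H]1[C@@H]2OC(=O)[C@H](C)[C@@H]2c2cc(C(=O)C[C@H](C)C(=O)O)n3c2[C@@H]1CCCC3 | intermediate
26 | γ-hydroxy acid: 25 with the ketone reduced to the (R)-carbinol | CC[C@H]1[C@@H]2OC(=O)[C@H](C)[C@@H]2c2cc([C@H](O)C[C@H](C)C(=O)O)n3c2[C@@H]1CCCC3 | intermediate
27 | CNP0232452.4: 22 carrying a trans (R at O–CH, S at CH–CH3) 3-methyl-γ-butyrolactone at the pyrrole α-carbon | CC[C@H]1[C@@H]2OC(=O)[C@H](C)[C@@H]2c2cc([C@H]3C[C@H](C)C(=O)O3)n3c2[C@@H]1CCCC3 | target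

**Count and risks**

Total steps: 14. Longest linear sequence: 12 steps (3 → 5 → 8 → 9 → 10 → 13 → 15 → 18 → 19 → 21 → 22 → 25 → 27).

Steps most likely to fail:

1. Step 6. Alkylation of the pyrrole at its second α-carbon, a mismatched facial bias from the neighbouring stereocenter, or aldol and β-elimination chemistry of the ylide in the basic stage may erode the one-pot annulation. Fallback: the two bonds are made one at a time. From 10, the same iminium-catalysed Friedel–Crafts alkylation is run with purchased 1-allyl-1H-pyrrole in excess, which suppresses over-alkylation, to give the N-allylpyrrole aldehyde F1. Methylenation with Ph3P=CH2 gives the N-allylpyrrole terminal diene F2, and ring-closing metathesis with the second-generation Grubbs catalyst closes the azepine with loss of ethene and returns to 13.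

2. Step 9. Intermolecular attack through the free, more nucleophilic pyrrole α-carbon (oligomerization) may outrun the intramolecular β-attack. Fallback: from 18, trichloroacetyl chloride without catalyst acylates the free α-carbon to give the trichloroacetylpyrrole butenolide F3. The acyl group blocks that carbon and directs electrophiles to the β-carbon remote from it, which is the one required, so AlCl3 should then close the ring to the trichloroacetyl tetracyclic lactone F4. Aqueous NaOH (haloform cleavage, lactone reclosed on acidification) gives the pyrrole-α-carboxylic acid F5, and protodecarboxylation in CF3CO2H returns to 19.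

3. Step 14. Hydride transfer to the electron-rich, amide-like ketone may be slow, and ionization of the pyrrolyl carbinol may cause loss of configuration at the O–CH carbon or over-reduction. Fallback: the lactone is attached as a preformed ring by C–C bond formation. Purchased (S)-2-methylpent-4-enoic acid is ozonized (O3, then Me2S) to the lactol F6 and acetylated (Ac2O, pyridine) to the lactol acetate F7. From 22, BF3·OEt2 at −78 °C ionizes the acetate to the cyclic acyloxocarbenium ion, which should alkylate the free pyrrole α-carbon anti to the ring methyl and give the trans lactone 27 directly, replacing steps 13 and 14.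

**Further compounds**

F1 | step 6 | (3R,4R,5S)-3-(1-allyl-1H-pyrrol-2-yl)-5-[(tert-butyldimethylsilyl)oxy]-4-ethyl-7-(trimethylsilyl)hept-6-ynal | CC[C@H]([C@@H](CC=O)c1cccn1CC=C)[C@@H](C#C[Si](C)(C)C)O[Si](C)(C)C(C)(C)C
F2 | step 6 | tert-butyl{[(3S,4R,5R)-5-(1-allyl-1H-pyrrol-2-yl)-4-ethyl-1-(trimethylsilyl)oct-7-en-1-yn-3-yl]oxy}dimethylsilane | CC[C@H]([C@@H](CC=C)c1cccn1CC=C)[C@@H](C#C[Si](C)(C)C)O[Si](C)(C)C(C)(C)C
F3 | step 9 | 2,2,2-trichloro-1-{(9R)-9-[(1R)-1-((2R)-5-oxo-2,5-dihydrofuran-2-yl)propyl]-8,9-dihydro-5H-pyrrolo[1,2-a]azepin-3-yl}ethan-1-one | CC[C@H]([C@H]1CC=CCn2c(C(=O)C(Cl)(Cl)Cl)ccc12)[C@@H]1OC(=O)C=C1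
F4 | step 9 | tetracyclic lactone 19 carrying a trichloroacetyl group on the pyrrole α-carbon | CC[C@H]1[C@@H]2OC(=O)C[C@@H]2c2cc(C(=O)C(Cl)(Cl)Cl)n3c2[C@@H]1CC=CC3
F5 | step 9 | tetracyclic lactone 19 carrying a carboxylic acid on the pyrrole α-carbon | CC[C@H]1[C@@H]2OC(=O)C[C@@H]2c2cc(C(=O)O)n3c2[C@@H]1CC=CC3
F6 | step 14 | (3S)-5-hydroxy-3-methyloxolan-2-one (mixture at the lactol carbon) | C[C@H]1CC(O)OC1=O
F7 | step 14 | (4S)-4-methyl-5-oxooxolan-2-yl acetate (mixture at the acetal carbon) | C[C@H]1CC(OC(C)=O)OC1=O
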